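## Retrosynthetic overview

- **Feature.** Ring C of the target (C1, C10, C9, C8, C7, C11), the oxygen on C10, the C15 carbon on C8, the CMe2 carbon C6 on C7 and the configuration of C7 are all present in (−)-verbenone. The two skeletons differ by one carbon: C5 sits between C1 and C6 in the target, whereas the terpene joins C1 and C6 directly in its cyclobutane.
- **Late disconnections.** The C10–O ester bond leads back to acid 29, made from dec-9-ynoic acid. The C15 acid leads back to the C8 methyl group (SeO2, then chlorite). The C12 aldehyde leads back to a tert-butyl ester.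
- **Ring A (C1–C2–C3–C4–C5)** is opened at C2–C3. Forward, a tert-butyl acetate arm on C1 closes onto a methyl ester arm on C5 by Dieckmann condensation, and the C3 oxygen is then removed.
- **Ring B (C1–C5–C6–C7–C11)** is opened at C5–C6. Forward, hydrogen-atom transfer to an isopropenyl group on C7 gives the C6 radical, which adds 5-exo to an enoate on C1.
- **Cyclohexenone 11** comes from verbenone by cleavage of the C1–C6 cyclobutane bond. The cleavage is run on the dihydro ketone and the enone is restored afterwards; C1 is built by formylation, alkylation and Wittig reaction. Ring order: C (from the terpene), then B, then A.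

Key step: step 7

Assumption: commercial (1S)-(−)-verbenone is taken as enantiomerically pure. Atoms carry cedrane numbers (C1 quaternary, C2 formyl-bearing, C3/C4 methylenes, C5 ring-fusion CH, C6 CMe2, C7 bridgehead, C8=C9, C10 carbinol carbon, C11 bridge CH2, C12 formyl, C15 carboxyl); side-chain atoms are primed.

## Route

Step 1
Reactants: 1 (1S,5S)-(−)-verbenone
Product: 2 (1S,4R,5S)-cis-verbanone (C8 methyl on the side of the CMe2 bridge)
Conditions: H2 (1 atm), 10% Pd/C, EtOAc, rt
Reagents that add atoms: none
Why: Heterogeneous catalytic hydrogenation adds H2 to C8=C9 from the face of the CH2 bridge (C11), the CMe2 bridge shielding the other, and this temporary saturation leaves C1–C6 as the only cyclobutane bond next to an acceptor in step 2, where the enone would also offer its vinylogous C6–C7 bond and, once opened, a tautomerisation to a phenol; the C8 centre made here is erased in step 6.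

Step 2
Reactants: 2 cis-verbanone
Product: 3 (4S,5R)-5-methyl-4-(prop-1-en-2-yl)cyclohex-1-en-1-yl acetate (methyl and isopropenyl cis)
Conditions: BF3·OEt2, Zn(OAc)2, Ac2O, 0 °C to rt
Reagents that add atoms: acetic anhydride, CC(=O)OC(C)=O
Why: Lewis-acid cyclobutane fragmentation of a pinane-type ketone: the strained C1–C6 bond, which overlaps with the complexed C10 carbonyl, breaks to the tertiary C6 cation and the C1=C10 enolate, the cation loses a methyl proton to give the isopropenyl group and the enolate is acetylated, so C7 keeps its configuration and the enol acetate marks C1 for the next step.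

Step 3
Reactants: 3 enol acetate; 4 2,2,2-trifluoroethyl formate
Product: 6 (2Z,4S,5R)-2-(hydroxymethylidene)-5-methyl-4-(prop-1-en-2-yl)cyclohexan-1-one, via lithium enolate 5 (not isolated)
Conditions: MeLi (2.1 equiv), Et2O, 0 °C; then 4, THF, −78 °C; 1 M HCl work-up
Reagents that add atoms: 2,2,2-trifluoroethyl formate (4), O=COCC(F)(F)F
Why: Cleavage of the enol acetate with methyllithium gives the C1 lithium enolate free of its C9 regioisomer, and crossed Claisen formylation with the activated formate at −78 °C attaches C5; the product rests as the chelated Z enol, so C1 carries no stereocentre yet.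

Step 4
Reactants: 6 hydroxymethylidene ketone; 7 tert-butyl bromoacetate
Product: 8 tert-butyl 2-[(1R,4R,5S)-1-formyl-4-methyl-2-oxo-5-(prop-1-en-2-yl)cyclohexyl]acetate (formyl cis to isopropenyl)
Conditions: K2CO3, NaI (10 mol %), acetone, rt
Reagents that add atoms: tert-butyl bromoacetate (7), CC(C)(C)OC(=O)CBr
Why: SN2 C-alkylation of the soft β-keto aldehyde enolate with an α-halo ester builds the quaternary C1, the electrophile entering axially on the ring face opposite to the C7 isopropenyl group (attack on the same face would be 1,3-diaxial to it), so that C2 ends trans and the formyl carbon C5 cis to C6; bringing C5 in first as a formyl group also avoids alkylating a C1–C5–C4 vinylogous enoate anion, which would react at C4.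

Step 5
Reactants: 8 keto aldehyde; 9 methyl (triphenylphosphoranylidene)acetate
Product: 10 methyl (E)-3-[(1R,4R,5S)-1-(2-tert-butoxy-2-oxoethyl)-4-methyl-2-oxo-5-(prop-1-en-2-yl)cyclohexyl]prop-2-enoate
Conditions: 9 (1.5 equiv), toluene, 80 °C
Reagents that add atoms: methyl (triphenylphosphoranylidene)acetate (9), COC(=O)C=P(c1ccccc1)(c1ccccc1)c1ccccc1
Why: Wittig olefination with a stabilised ylide takes only the aldehyde (the hindered C10 ketone is inert), is E-selective and is neutral enough not to deformylate the non-enolisable β-keto aldehyde.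

Step 6
Reactants: 10 saturated keto diester
Product: 11 methyl (E)-3-[(1R,5R)-1-(2-tert-butoxy-2-oxoethyl)-4-methyl-2-oxo-5-(prop-1-en-2-yl)cyclohex-3-en-1-yl]prop-2-enoate
Conditions: IBX (2.0 equiv), DMSO–fluorobenzene (1:2), 70 °C
Reagents that add atoms: none
Why: IBX dehydrogenation of the ketone through its only possible enol (C9=C10, C1 being quaternary) restores the C8=C9 enone and removes the temporary C8 centre without base, which matters because C7–H is now doubly allylic and γ to the carbonyl.

Step 7
Reactants: 11 cyclohexenone with cis isopropenyl and enoate arms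
Product: 12 methyl 2-[(1R,5S,7S)-1-(2-tert-butoxy-2-oxoethyl)-4,6,6-trimethyl-2-oxobicyclo[3.2.1]oct-3-en-7-yl]acetate (C4 arm exo on C5, on the C11 side)
Conditions: Fe(acac)3 (30 mol %), PhSiH3 (2.5 equiv), degassed EtOH (0.02 M), 60 °C
Reagents that add atoms: none
Why: An iron hydride formed from Fe(acac)3 and PhSiH3 passes a hydrogen atom to the CH2 terminus of the isopropenyl group, the only electron-rich alkene in 11, and leaves the tertiary radical at C6. This nucleophilic radical adds to C5, the β-carbon of the enoate on C1, and the α-ester radical at C4 is reduced by iron(II) and protonated by ethanol, which is the iron-catalysed reductive olefin coupling (a hydrogen-atom-transfer Giese reaction) run within one molecule. Ring B (C1–C5–C6–C7–C11) closes 5-exo-trig, and this closure at the same time creates the bicyclo[3.2.1]oct-3-en-2-one made up of rings B and C. The one new stereocentre, C5, is fixed by the enoate rotamer: C6 can only reach the face of C5 turned towards it, and the rotamer that holds C4 outward on the C11 side (exo) should be preferred to the one that pushes the ester chain under the C8–C9–C10 bridge. The step needs chemoselectivity among three alkenes, which rests on the slow hydrogen-atom transfer to the two electron-poor ones, on the polarity mismatch of a 6-endo attack at C4, and on the ring enone being out of reach, since a bond from C6 to C8 or C9 would make a cyclopropane or a cyclobutane. The cis relation of the two arms set in step 4 and the A(1,2) strain between the C8 methyl group and the C7 substituent, which keeps the radical centre pseudo-axial, bring C6 and C5 within bonding distance.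

Step 8
Reactants: 12 bicyclic keto diester
Product: 13 tert-butyl 3,10-dioxocedr-8-en-12-oate (β-keto ester, C2 labile, drawn with the ester on the C11 side)
Conditions: LiHMDS (2.5 equiv), THF, −78 to 0 °C; AcOH quench
Reagents that add atoms: none
Why: Dieckmann condensation: the C2 enolate of the tert-butyl acetate arm attacks the methyl ester carbonyl C3 and closes ring A (C1–C2–C3–C4–C5) cis-fused on the exo C4 arm, the tert-butyl ester being too poor an acceptor for the reverse closure from C4 and the amide base at low temperature limiting retro-Michael opening of C1–C5.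

Step 9
Reactants: 13 β-keto ester
Product: 14 tert-butyl 10-oxo-3-(trifluoromethylsulfonyloxy)cedra-2,8-dien-12-oate
Conditions: Tf2O, i-Pr2NEt, CH2Cl2, −78 °C
Reagents that add atoms: trifluoromethanesulfonic anhydride, O=S(=O)(OS(=O)(=O)C(F)(F)F)C(F)(F)F
Why: O-Sulfonylation of the β-keto ester enol, the most acidic site so that the amine base leaves the enone alone, fixes the C3 oxygen as a leaving group on a C2=C3 bond.

Step 10
Reactants: 14 enol triflate
Product: 15 tert-butyl 10-oxocedra-2,8-dien-12-oate
Conditions: Pd(OAc)2 (5 mol %), PPh3 (10 mol %), HCO2H, Et3N, DMF, 60 °C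
Reagents that add atoms: none
Why: Palladium-catalysed formate reduction of a vinyl triflate (oxidative addition, formate decarboxylation, reductive elimination) replaces C3–O by C3–H and touches neither enone nor ester.

Step 11
Reactants: 15 enone enoate
Product: 16 cedra-2,8-diene-10,12-diol (C10 configuration immaterial)
Conditions: DIBAL-H (5 equiv), CH2Cl2, −78 to 0 °C; aq. Rochelle salt
Reagents that add atoms: none
Why: DIBAL-H reduction takes the tert-butyl enoate to the primary allylic alcohol and the enone to the allylic alcohol by 1,2-addition, and the C10 configuration formed here is of no consequence because step 12 removes it.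

Step 12
Reactants: 16 diol
Product: 17 10-oxocedra-2,8-dien-12-al
Conditions: Dess–Martin periodinane (2.5 equiv), CH2Cl2, rt
Reagents that add atoms: none
Why: Dess–Martin oxidation of both allylic alcohols gives the C12 enal and returns the C10 enone under neutral conditions, so that steps 11 and 12 together turn the C12 ester into the aldehyde.

Step 13
Reactants: 17 enone enal
Product: 19 10-oxocedr-8-en-12-al (formyl group on the C11 side), via C2-epimeric aldehyde 18 (not isolated)
Conditions: [(Ph3P)CuH]6 (0.4 equiv), benzene, H2O (5 equiv), rt; then DBU (0.2 equiv), CH2Cl2, rt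
Reagents that add atoms: none
Why: Copper hydride conjugate reduction delivers hydride to the unhindered β-carbon C3 of the enal far faster than to the fully substituted β-carbon C8 of the ring enone, and base-catalysed epimerisation through the enolate then sets C2 under thermodynamic control, with the formyl group pseudo-equatorial on ring A, on the C11 side and away from the C10 oxygen.

Step 14
Reactants: 19 keto aldehyde
Product: 20 12,12-(ethylenedioxy)cedr-8-en-10-one
Conditions: HOCH2CH2OH, PPTS (cat.), benzene, reflux, Dean–Stark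
Reagents that add atoms: ethylene glycol, OCCO
Why: Acid-catalysed acetalisation is selective for the aldehyde over the hindered conjugated ketone, masks C12 against the oxidations and the hydride of steps 15 to 18, and locks C2.

Step 15
Reactants: 20 enone acetal
Product: 21 12,12-(ethylenedioxy)-10-oxocedr-8-en-15-al
Conditions: SeO2 (1.5 equiv), 1,4-dioxane, 90 °C
Reagents that add atoms: selenium dioxide, O=[Se]=O
Why: Riley oxidation of the γ-methyl group of a β-methyl enone, a reaction known for verbenone itself, can only take place at C15 because C7–H stands at a bridgehead and C1 has no hydrogen.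

Step 16
Reactants: 21 keto enal
Product: 22 12,12-(ethylenedioxy)-10-oxocedr-8-en-15-oic acid
Conditions: NaClO2, NaH2PO4, 2-methyl-2-butene, t-BuOH–H2O, 0 °C to rt
Reagents that add atoms: sodium chlorite, [Na+].[O-]Cl=O
Why: Pinnick oxidation converts the enal to the acid at pH 3–4, which the dioxolane tolerates, with 2-methyl-2-butene taking up the hypochlorous acid.

Step 17
Reactants: 22 keto acid
Product: 23 tert-butyl 12,12-(ethylenedioxy)-10-oxocedr-8-en-15-oate
Conditions: Cl3CC(=NH)Ot-Bu, CH2Cl2–cyclohexane, rt
Reagents that add atoms: tert-butyl 2,2,2-trichloroacetimidate, CC(C)(C)OC(=N)C(Cl)(Cl)Cl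
Why: O-Alkylation of the acid with the trichloroacetimidate needs no added acid catalyst, spares the dioxolane, and gives an ester that leaves in the same acid step as the other two protecting groups.

Step 18
Reactants: 23 keto ester
Product: 24 tert-butyl 12,12-(ethylenedioxy)-10-hydroxycedr-8-en-15-oate (hydroxyl on the side of the C5–C6 bridge)
Conditions: NaBH4, CeCl3·7H2O, MeOH, −40 °C
Reagents that add atoms: none
Why: Luche reduction gives 1,2-addition to the 4-oxo-enoate, and hydride should come to C10 from the side of the one-carbon bridge C11, anti to the nearly perpendicular C1–C5 bond of the two-carbon bridge, so that the hydroxyl ends on the C5–C6 side as in the target.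

Step 19
Reactants: 25 dec-9-ynoic acid; 26 (6-bromohexyloxy)(tert-butyl)dimethylsilane
Product: 28 16-(tert-butyldimethylsilyloxy)hexadec-9-ynoic acid, via dilithio dianion 27 (not isolated)
Conditions: n-BuLi (2.1 equiv), THF–DMPU, −78 to 0 °C; then 26, 0 °C to rt; cold dilute HCl work-up
Reagents that add atoms: (6-bromohexyloxy)(tert-butyl)dimethylsilane (26), BrCCCCCCO[Si](C)(C)C(C)(C)C
Why: SN2 alkylation of the carboxylate–acetylide dianion of a terminal alkynoic acid with a primary bromide joins C10′ to C11′ and gives the C16 chain in one step.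

Step 20
Reactants: 28 ynoic acid
Product: 29 (Z)-16-(tert-butyldimethylsilyloxy)hexadec-9-enoic acid
Conditions: H2 (1 atm), Lindlar catalyst, quinoline, EtOAc, rt
Reagents that add atoms: none
Why: Lindlar semihydrogenation adds H2 syn to the alkyne and sets the 9′Z alkene.

Step 21
Reactants: 24 allylic alcohol; 29 side-chain acid
Product: 30 fully protected ester (C10 O-acyl, C15 tert-butyl ester, C12 dioxolane, C16′ silyl ether)
Conditions: DCC, DMAP, CH2Cl2, rt
Reagents that add atoms: (Z)-16-(tert-butyldimethylsilyloxy)hexadec-9-enoic acid (29), OC(=O)CCCCCCC/C=C\CCCCCCO[Si](C)(C)C(C)(C)C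
Why: Steglich esterification with DMAP as acyl-transfer catalyst acylates the hindered C10 allylic alcohol with retention, no other free hydroxyl or carboxyl group being present.

Step 22
Reactants: 30 protected ester
Product: 31 target CNP0214056.2
Conditions: TFA–CH2Cl2–H2O (10:10:1), 0 °C to rt; aq. NaHCO3 work-up
Reagents that add atoms: water, O
Why: Acidolysis removes all three acid-labile groups at once (tert-butyl ester by alkyl–oxygen cleavage, dioxolane by hydrolysis, primary silyl ether by solvolysis), the C10 allylic ester being kept from ionising by the electron-poor C8=C9 bond and C2 already resting in its more stable configuration.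

## Compound list

1 | (1S,5S)-(−)-verbenone | CC1=CC(=O)[C@H]2C[C@@H]1C2(C)C | starting material
2 | (1S,4R,5S)-cis-verbanone | C[C@@H]1CC(=O)[C@H]2C[C@@H]1C2(C)C | intermediate
3 | (4S,5R)-5-methyl-4-(prop-1-en-2-yl)cyclohex-1-en-1-yl acetate | CC(=O)OC1=CC[C@H](C(C)=C)[C@H](C)C1 | intermediate
4 | 2,2,2-trifluoroethyl formate | O=COCC(F)(F)F | starting material
5 | lithium (4S,5R)-5-methyl-4-(prop-1-en-2-yl)cyclohex-1-en-1-olate | [Li+].[O-]C1=CC[C@H](C(C)=C)[C@H](C)C1 | intermediate
6 | (2Z,4S,5R)-2-(hydroxymethylidene)-5-methyl-4-(prop-1-en-2-yl)cyclohexan-1-one | O=C1C[C@@H](C)[C@@H](C(C)=C)C/C1=C/O | intermediate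
7 | tert-butyl bromoacetate | CC(C)(C)OC(=O)CBr | starting material
8 | tert-butyl 2-[(1R,4R,5S)-1-formyl-4-methyl-2-oxo-5-(prop-1-en-2-yl)cyclohexyl]acetate | CC(=C)[C@H]1C[C@@](C=O)(C(=O)C[C@H]1C)CC(=O)OC(C)(C)C | intermediate
9 | methyl (triphenylphosphoranylidene)acetate | COC(=O)C=P(c1ccccc1)(c1ccccc1)c1ccccc1 | starting material
10 | methyl (E)-3-[(1R,4R,5S)-1-(2-tert-butoxy-2-oxoethyl)-4-methyl-2-oxo-5-(prop-1-en-2-yl)cyclohexyl]prop-2-enoate | CC(=C)[C@H]1C[C@@](/C=C/C(=O)OC)(C(=O)C[C@H]1C)CC(=O)OC(C)(C)C | intermediate
11 | methyl (E)-3-[(1R,5R)-1-(2-tert-butoxy-2-oxoethyl)-4-methyl-2-oxo-5-(prop-1-en-2-yl)cyclohex-3-en-1-yl]prop-2-enoate | CC(=C)[C@H]1C[C@@](/C=C/C(=O)OC)(C(=O)C=C1C)CC(=O)OC(C)(C)C | intermediate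
12 | methyl 2-[(1R,5S,7S)-1-(2-tert-butoxy-2-oxoethyl)-4,6,6-trimethyl-2-oxobicyclo[3.2.1]oct-3-en-7-yl]acetate | CC1(C)[C@H]2C[C@](CC(=O)OC(C)(C)C)(C(=O)C=C2C)[C@H]1CC(=O)OC | intermediate
13 | tert-butyl 3,10-dioxocedr-8-en-12-oate | CC1(C)[C@H]2C[C@@]3(C(=O)C=C2C)[C@@H](C(=O)OC(C)(C)C)C(=O)C[C@@H]13 | intermediate
14 | tert-butyl 10-oxo-3-(trifluoromethylsulfonyloxy)cedra-2,8-dien-12-oate | CC1(C)[C@H]2C[C@@]3(C(=O)C=C2C)C(C(=O)OC(C)(C)C)=C(OS(=O)(=O)C(F)(F)F)C[C@@H]13 | intermediate
15 | tert-butyl 10-oxocedra-2,8-dien-12-oate | CC1(C)[C@H]2C[C@@]3(C(=O)C=C2C)C(C(=O)OC(C)(C)C)=CC[C@@H]13 | intermediate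
16 | cedra-2,8-diene-10,12-diol | CC1(C)[C@H]2C[C@@]3([C@@H](O)C=C2C)C(CO)=CC[C@@H]13 | intermediate
17 | 10-oxocedra-2,8-dien-12-al | CC1(C)[C@H]2C[C@@]3(C(=O)C=C2C)C(C=O)=CC[C@@H]13 | intermediate
18 | 2-epi-10-oxocedr-8-en-12-al | CC1(C)[C@H]2C[C@@]3(C(=O)C=C2C)[C@H](C=O)CC[C@@H]13 | intermediate
19 | 10-oxocedr-8-en-12-al | CC1(C)[C@H]2C[C@@]3(C(=O)C=C2C)[C@@H](C=O)CC[C@@H]13 | intermediate
20 | 12,12-(ethylenedioxy)cedr-8-en-10-one | CC1(C)[C@H]2C[C@@]3(C(=O)C=C2C)[C@@H](C4OCCO4)CC[C@@H]13 | intermediate
21 | 12,12-(ethylenedioxy)-10-oxocedr-8-en-15-al | CC1(C)[C@H]2C[C@@]3(C(=O)C=C2C=O)[C@@H](C4OCCO4)CC[C@@H]13 | intermediate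
22 | 12,12-(ethylenedioxy)-10-oxocedr-8-en-15-oic acid | CC1(C)[C@H]2C[C@@]3(C(=O)C=C2C(=O)O)[C@@H](C4OCCO4)CC[C@@H]13 | intermediate
23 | tert-butyl 12,12-(ethylenedioxy)-10-oxocedr-8-en-15-oate | CC1(C)[C@H]2C[C@@]3(C(=O)C=C2C(=O)OC(C)(C)C)[C@@H](C4OCCO4)CC[C@@H]13 | intermediate
24 | tert-butyl 12,12-(ethylenedioxy)-10-hydroxycedr-8-en-15-oate | CC1(C)[C@H]2C[C@@]3([C@@H](O)C=C2C(=O)OC(C)(C)C)[C@@H](C4OCCO4)CC[C@@H]13 | intermediate
25 | dec-9-ynoic acid | C#CCCCCCCCC(=O)O | starting material
26 | (6-bromohexyloxy)(tert-butyl)dimethylsilane | BrCCCCCCO[Si](C)(C)C(C)(C)C | starting material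
27 | dilithium salt of dec-9-ynoic acid (carboxylate and acetylide) | [Li+].[Li+].[C-]#CCCCCCCCC(=O)[O-] | intermediate
28 | 16-(tert-butyldimethylsilyloxy)hexadec-9-ynoic acid | OC(=O)CCCCCCCC#CCCCCCCO[Si](C)(C)C(C)(C)C | intermediate
29 | (Z)-16-(tert-butyldimethylsilyloxy)hexadec-9-enoic acid | OC(=O)CCCCCCC/C=C\CCCCCCO[Si](C)(C)C(C)(C)C | intermediate
30 | tert-butyl 10-[(Z)-16-(tert-butyldimethylsilyloxy)hexadec-9-enoyloxy]-12,12-(ethylenedioxy)cedr-8-en-15-oate | CC1(C)[C@H]2C[C@@]3([C@@H](OC(=O)CCCCCCC/C=C\CCCCCCO[Si](C)(C)C(C)(C)C)C=C2C(=O)OC(C)(C)C)[C@@H](C4OCCO4)CC[C@@H]13 | intermediate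
31 | CNP0214056.2, 10-[(Z)-16-hydroxyhexadec-9-enoyloxy]-12-oxocedr-8-en-15-oic acid | CC1(C)[C@H]2C[C@@]3([C@@H](OC(=O)CCCCCCC/C=C\CCCCCCO)C=C2C(=O)O)[C@@H](C=O)CC[C@@H]13 | target

## Step count and risk

Total step count: 22. Longest linear sequence: 20 (steps 1–18, 21, 22).

Steps most likely to fail:

**1. Step 7.** The tertiary C6 radical may be quenched by a second hydrogen-atom transfer before it closes onto the crowded C5. It may also hand back the C7 hydrogen and leave the conjugated isopropylidene dienone. The fallback makes the same radical without any metal hydride in the flask.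
- It sets out from 11. A Mukaiyama hydration (Mn(dpm)3, PhSiH3, O2, i-PrOH, 0 °C), in which dissolved oxygen intercepts the radical, should give the tertiary alcohol F1.
- Acylation with methyl chlorooxoacetate (Et3N, DMAP, CH2Cl2) gives the methyl oxalate F2.
- One equivalent of aqueous CsOH in THF hydrolyses only the activated oxalate ester to the caesium oxalate F3.
- Visible-light photoredox double decarboxylation (iridium photocatalyst, DME–DMF, water, blue light) releases the C6 radical, which has no competing hydrogen donor and adds to C5. The α-ester radical is reduced by the photocatalyst and protonated, and the sequence comes back at 12.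

**2. Step 8.** The C4 enolate may expel C1 by retro-Michael cleavage of C1–C5. Enolisation at the neopentyl C2 may stay incomplete. Equilibration may lead to closure in the wrong sense. The fallback forms the same C2–C3 bond by alkylation instead of acylation, so that no C3 oxygen has to be removed.
- It sets out from 12. LiBH4 (Et2O, MeOH, 0 °C) reduces the ketone and the methyl ester but not the tert-butyl ester, and gives the diol F4.
- I2, PPh3 and imidazole convert the primary alcohol into the iodide F5.
- KHMDS (2.2 equiv, THF, −78 to 0 °C) closes ring A by 5-exo-tet enolate alkylation to the hydroxy ester F6.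
- LiAlH4 gives the saturated diol F7.
- Dess–Martin oxidation of both alcohols, followed by DBU equilibration at C2, comes back at 19 and bypasses steps 8 to 13.

**3. Step 13.** Hydride may also reach the ring enone or add 1,2 to the aldehyde, and the epimer ratio at C2 may settle less cleanly than expected. The fallback removes the competing enone before the conjugate reduction and sets C2 at the ester stage.
- It sets out from 15. Luche reduction gives the hydroxy dienoate F8.
- Magnesium in methanol reduces the only remaining electron-poor alkene to the hydroxy ester F6.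
- In F6 the C10 hydroxyl on the lower face disfavours the lower-face ester, and KOt-Bu in t-BuOH can complete the equilibration.
- LiAlH4 to the saturated diol F7 and Dess–Martin oxidation come back at 19.

## Further compounds

F1 | step 7 | methyl (E)-3-[(1R,5S)-1-(2-tert-butoxy-2-oxoethyl)-5-(2-hydroxypropan-2-yl)-4-methyl-2-oxocyclohex-3-en-1-yl]prop-2-enoate | CC(C)(O)[C@H]1C[C@@](/C=C/C(=O)OC)(C(=O)C=C1C)CC(=O)OC(C)(C)C
F2 | step 7 | methyl oxalate of F1 | COC(=O)C(=O)OC(C)(C)[C@H]1C[C@@](/C=C/C(=O)OC)(C(=O)C=C1C)CC(=O)OC(C)(C)C
F3 | step 7 | caesium oxalate of F1 | [Cs+].[O-]C(=O)C(=O)OC(C)(C)[C@H]1C[C@@](/C=C/C(=O)OC)(C(=O)C=C1C)CC(=O)OC(C)(C)C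
F4 | step 8 | tert-butyl 2-[2-hydroxy-7-(2-hydroxyethyl)-4,6,6-trimethylbicyclo[3.2.1]oct-3-en-1-yl]acetate | CC1(C)[C@H]2C[C@](CC(=O)OC(C)(C)C)([C@@H](O)C=C2C)[C@H]1CCO
F5 | step 8 | tert-butyl 2-[2-hydroxy-7-(2-iodoethyl)-4,6,6-trimethylbicyclo[3.2.1]oct-3-en-1-yl]acetate | CC1(C)[C@H]2C[C@](CC(=O)OC(C)(C)C)([C@@H](O)C=C2C)[C@H]1CCI
F6 | step 8 | tert-butyl 10-hydroxycedr-8-en-12-oate | CC1(C)[C@H]2C[C@@]3([C@@H](O)C=C2C)[C@@H](C(=O)OC(C)(C)C)CC[C@@H]13
F7 | step 8 | cedr-8-ene-10,12-diol | CC1(C)[C@H]2C[C@@]3([C@@H](O)C=C2C)[C@@H](CO)CC[C@@H]13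
F8 | step 13 | tert-butyl 10-hydroxycedra-2,8-dien-12-oate | CC1(C)[C@H]2C[C@@]3([C@@H](O)C=C2C)C(C(=O)OC(C)(C)C)=CC[C@@H]13
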